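I start with the easy step, solid substrate going into solution, and assume its rate is proportional to the room left below a ceiling: rate = k_d(c_sat − c), where c is the dissolved substrate and k_d a rate constant.

| flask | solid substrate | partner | remark | time |
|---|---|---|---|---|
| Wednesday's | 1.6 M | 2.2 M | run made earlier |  |
| flask | 1.6 M | 1.12 M |  | 12 h |

Wednesday's run (percent of the solid substrate charged)

| time / min | target / % | dissolved substrate / % | solid substrate / % |
|---|---|---|---|
| 6.00 | 0 | 6 | 95 |
| 20.0 | 0 | 20 | 86 |
| 30.0 | 0 | 24 | 76 |
| 50.0 | 0 | 35 | 63 |
| 80.0 | 0 | 44 | 58 |

(each reading ± 2 percentage points)

- solid, in amounts per volume of the solution: solid substrate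
- at the start none of the solid substrate is in solution
- dissolved substrate means what is dissolved; the solid is not counted in it

- amount of target at 12 h, in percent of the solid substrate charged
- concentration of dissolved substrate in solution at 12 h, in percent of saturation

In Wednesday's run the first 30.0 min give 0.0128 M min⁻¹ at a mean c of 0.192 M. The stretch from 50.0 min to 80.0 min gives 0.00480 M min⁻¹ at 0.632 M. A straight line through these two points has slope k_d = 0.0182 min⁻¹ and reaches zero rate at 0.896 M: this is c_sat, the saturation concentration, the most dissolved substrate the solution takes.

The flask is charged with 1.6 M of solid substrate, more than this ceiling, so I expect solid to remain. Its 12 h span 13.1 times 1/k_d, so I reckon the flask saturated by then, near 56.0% of the charge dissolved.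

For the target I can reckon a bound. Assume its rate is first order in dissolved substrate and in partner, and that Wednesday's run held as much as one scatter width, 2 percentage points, at 80.0 min. The time integral of c under the rise above, and the partner charges, then multiply that by 8.95 for the flask if partner stayed as charged. My ceiling on y is therefore 17.9%.

The forecast gives 4% and 99%, saying “The data only bound it, so I expect a few percent.” The flask gives 3.63% of target and 99.9% of saturation, with 36.4% of the charge still solid at 12.0 h.

    solid substrate ⇌ dissolved substrate, rate k1*(cs1 - [dissolved substrate]) while solid is left; crystals form when [dissolved substrate] > cs1 (solubility = 0.960 M, k = 2.80 × 10⁻⁴ s⁻¹)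
    2 partner → homo dimer (k = 5.20 × 10⁻⁵ L mol⁻¹ s⁻¹)
    dissolved substrate + partner → target (k = 1.10 × 10⁻⁵ L mol⁻¹ s⁻¹)
    solid substrate → decomposition product (k = 1.70 × 10⁻⁸ s⁻¹)
    partner → side product (k = 7.90 × 10⁻⁵ s⁻¹)

The neighbouring flask is charged with 0.64 M of solid substrate, less than c_sat, its other charges and its time being those of the flask. The ceiling share there is 140% of the charge, so the same reckoning says the solid dissolves completely and the solution stays below saturation. That neighbour holds 0% solid and 92.9% dissolved at 12.0 h, which is 0.595 M, or 66.4% of my c_sat. Its target stands at 7.10%.

The numbers in the tables were computed on assumed constants, noise included.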